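Ring A is built last, onto a finished pyranone ring C that already carries ring B at C2 and the methoxy group at C3. Ring A is a resorcinol: O5 and O7 are meta, C6 bears hydrogen, and the ring is fused to ring C through C4a–C8a. Photochemical Wolff rearrangement of a 6-(diazoacetyl)pyranone gives a pyranonyl ketene that takes up (triisopropylsilyloxy)acetylene. In one operation this creates the four bonds C4a–C5, C5–C6, C7–C8 and C8–C8a, delivering O5 as a free chelated phenol and O7 as a silyl ether. The precursor is assembled from kojic acid and a vanillin-derived arylboronate by cross-coupling, oxidation and diazoketone formation.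

Key step: step 11

Assumption: 4-(benzyloxy)-3-methoxybenzaldehyde (the benzyl ether of vanillin), kojic acid and acetylene are purchased; (triisopropylsilyloxy)acetylene is not taken to be a stock item and is made in step 10.

Protecting groups: benzyl sits on O5' and methoxymethyl on O2', so that O5' is freed by neutral hydrogenolysis while O7 still carries silicon, and every operation after the acetylation only removes groups.

Step 1
Reactants: 1 4-(benzyloxy)-3-methoxybenzaldehyde
Product: 3 4-(benzyloxy)-3-methoxyphenol, via aryl formate 2 (not isolated)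
Conditions: mCPBA, CH2Cl2, 0 °C to rt; NaHCO3 wash; then K2CO3 (cat.), MeOH, rt
Reagents that add atoms: mCPBA OOC(=O)c1cccc(Cl)c1
Why: Baeyer–Villiger oxidation of an electron-rich benzaldehyde should migrate the aryl group to oxygen (Dakin-type outcome), and catalytic methanolysis should cleave the aryl formate without touching the benzyl ether.

Step 2
Reactants: 3 4-(benzyloxy)-3-methoxyphenol
Product: 4 1-(benzyloxy)-2-methoxy-4-(methoxymethoxy)benzene
Conditions: MOMCl, i-Pr2NEt, CH2Cl2, 0 °C to rt
Reagents that add atoms: chloromethyl methyl ether COCCl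
Why: O-alkylation of the phenol with the reactive chloromethyl ether under amine base is a standard acetal protection that leaves the benzyl and methyl ethers untouched.

Step 3
Reactants: 4 1-(benzyloxy)-2-methoxy-4-(methoxymethoxy)benzene
Product: 5 1-(benzyloxy)-5-bromo-2-methoxy-4-(methoxymethoxy)benzene
Conditions: NBS, MeCN, 0 °C
Reagents that add atoms: N-bromosuccinimide O=C1CCC(=O)N1Br
Why: Electrophilic aromatic bromination should go to the one position that is para to the methoxy group and ortho to the methoxymethoxy group, since the position between the two ethers is hindered and the position ortho to the benzyloxy group is activated by one oxygen only.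

Step 4
Reactants: 5 1-(benzyloxy)-5-bromo-2-methoxy-4-(methoxymethoxy)benzene
Product: 7 2-[5-(benzyloxy)-4-methoxy-2-(methoxymethoxy)phenyl]-4,4,5,5-tetramethyl-1,3,2-dioxaborolane, via aryllithium 6 (not isolated)
Conditions: n-BuLi, THF, −78 °C; then i-PrOBpin, −78 °C to rt; aq. NH4Cl
Reagents that add atoms: 2-isopropoxy-4,4,5,5-tetramethyl-1,3,2-dioxaborolane CC(C)OB1OC(C)(C)C(C)(C)O1
Why: Bromine–lithium exchange at −78 °C should outrun deprotonation between the ethers, and the aryllithium is trapped by the borate ester; the pinacol ester is chosen because it resists protodeboronation better than the free ortho-alkoxy boronic acid.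

Step 5
Reactants: 8 kojic acid (5-hydroxy-2-(hydroxymethyl)-4H-pyran-4-one)
Product: 9 2-bromo-3-hydroxy-6-(hydroxymethyl)-4H-pyran-4-one
Conditions: NBS, DMF, 0 °C to rt
Reagents that add atoms: N-bromosuccinimide O=C1CCC(=O)N1Br
Why: The enolic hydroxyl activates the adjacent C6 of kojic acid, the site at which this pyranone takes up electrophiles, so electrophilic bromination should stop at the 6-monobromide.

Step 6
Reactants: 9 2-bromo-3-hydroxy-6-(hydroxymethyl)-4H-pyran-4-one
Product: 10 2-bromo-6-(hydroxymethyl)-3-methoxy-4H-pyran-4-one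
Conditions: MeI, K2CO3, acetone, rt
Reagents that add atoms: iodomethane CI
Why: Williamson etherification should be selective for the acidic enolic hydroxyl, which alone is deprotonated by carbonate, over the primary alcohol.

Step 7
Reactants: 10 2-bromo-6-(hydroxymethyl)-3-methoxy-4H-pyran-4-one; 7 2-[5-(benzyloxy)-4-methoxy-2-(methoxymethoxy)phenyl]-4,4,5,5-tetramethyl-1,3,2-dioxaborolane
Product: 11 2-[5-(benzyloxy)-4-methoxy-2-(methoxymethoxy)phenyl]-6-(hydroxymethyl)-3-methoxy-4H-pyran-4-one
Conditions: Pd(OAc)2 (5 mol %), SPhos (10 mol %), K3PO4, toluene/H2O (10:1), 80 °C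
Reagents that add atoms: none
Why: Suzuki–Miyaura coupling; the 2-bromopyranone is a vinylogous acyl bromide that should add readily to zerovalent palladium, the biarylphosphine ligand suits an ortho-substituted electron-rich boron partner, and the free alcohol is tolerated.

Step 8
Reactants: 11 2-[5-(benzyloxy)-4-methoxy-2-(methoxymethoxy)phenyl]-6-(hydroxymethyl)-3-methoxy-4H-pyran-4-one
Product: 13 6-[5-(benzyloxy)-4-methoxy-2-(methoxymethoxy)phenyl]-5-methoxy-4-oxo-4H-pyran-2-carboxylic acid, via aldehyde 12 (not isolated)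
Conditions: TEMPO (0.2 equiv), PhI(OAc)2 (2.2 equiv), MeCN/H2O (1:1), rt
Reagents that add atoms: water O
Why: Oxoammonium (TEMPO) oxidation gives the electron-poor aldehyde, whose hydrate is oxidised again to the acid under nearly neutral conditions that the acetal, the benzyl ether and the electron-rich arene should survive.

Step 9
Reactants: 13 6-[5-(benzyloxy)-4-methoxy-2-(methoxymethoxy)phenyl]-5-methoxy-4-oxo-4H-pyran-2-carboxylic acid
Product: 15 2-[5-(benzyloxy)-4-methoxy-2-(methoxymethoxy)phenyl]-6-(diazoacetyl)-3-methoxy-4H-pyran-4-one, via acid chloride 14 (not isolated)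
Conditions: 1-chloro-N,N,2-trimethylprop-1-en-1-amine, CH2Cl2, 0 °C to rt; then CH2N2 (4 equiv), Et2O, 0 °C
Reagents that add atoms: diazomethane C=[N+]=[N-]
Why: The chloroenamine makes the acid chloride without free HCl, so the methoxymethyl ether is safe, and acylation of excess diazomethane (first stage of an Arndt–Eistert sequence) should be much faster than dipolar addition to the pyranone double bond.

Step 10
Reactants: 16 acetylene
Product: 19 (triisopropylsilyloxy)acetylene, via lithium acetylide 17 (not isolated), via lithium ethynolate 18 (not isolated)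
Conditions: C2H2 (excess), n-BuLi, THF, −78 °C; LiOOt-Bu (from t-BuOOH and n-BuLi, THF, −78 °C), −78 to −20 °C; then TIPSOTf, −78 °C to rt
Reagents that add atoms: tert-butyl hydroperoxide CC(C)(C)OO; triisopropylsilyl trifluoromethanesulfonate CC(C)[Si](OS(=O)(=O)C(F)(F)F)(C(C)C)C(C)C
Why: Transfer of electrophilic oxygen from lithium tert-butyl peroxide to a lithium acetylide is the usual entry to lithium ynolates from terminal alkynes, and the bulky silyl triflate should silylate the ynolate on oxygen to give the thermally robust silyl ynol ether; excess acetylene and low temperature hold the monolithium acetylide.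

Step 11
Reactants: 15 2-[5-(benzyloxy)-4-methoxy-2-(methoxymethoxy)phenyl]-6-(diazoacetyl)-3-methoxy-4H-pyran-4-one; 19 (triisopropylsilyloxy)acetylene
Product: 24 2-[5-(benzyloxy)-4-methoxy-2-(methoxymethoxy)phenyl]-5-hydroxy-3-methoxy-7-[(triisopropylsilyl)oxy]-4H-chromen-4-one, via ketene 20 (not isolated), via cyclobutenone 21 (not isolated), via dienylketene 22 (not isolated), via cyclohexadienone 23 (not isolated)
Conditions: 19 (2.5 equiv), degassed ClCH2CH2Cl, hν (medium-pressure Hg lamp, Pyrex filter, >300 nm), 20 °C until 15 is consumed; then 80 °C in the dark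
Reagents that add atoms: none
Why: Light expels N2 from the diazoketone and the pyranonyl group shifts from the acyl carbon to the former diazo carbon (C8–C8a), giving a ketene conjugated with the C4a=C8a double bond of ring C; a (2+2) cycloaddition with the siloxyalkyne (C5–C6 and C7–C8) then gives a 3-siloxycyclobutenone, which opens in a four-electron electrocyclic step, by light or heat, to a dienylketene. Ring A is closed by six-electron electrocyclization of this dienylketene onto C4a (C4a–C5), and tautomerization of the resulting cyclohexadienone gives the phenol. The closest known reaction is the Danheiser benzannulation in its diazoketone variant with siloxyalkynes, which converts aryl, heteroaryl and alkenyl diazomethyl ketones into monosilylated resorcinols. No stereocenter is left in the product; the stereocenters of the cyclobutenone and the cyclohexadienone are racemic and are erased on aromatization. The selectivity needed is regiochemical: the unsubstituted carbon of the polarized ynol ether bonds to the ketene carbonyl carbon, which puts silyloxy on C7, hydrogen on C6 and the free hydroxyl on C5, and closure can only take place at C4a because the other neighbour of C8a is the ring oxygen. Irradiation above 300 nm with thermal completion should limit secondary photochemistry of the pyranone and of the 3-methoxyflavone formed, and the new 5-hydroxyl, held in a hydrogen bond to the C4 carbonyl, should not be acylated by ketene.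

Step 12
Reactants: 24 2-[5-(benzyloxy)-4-methoxy-2-(methoxymethoxy)phenyl]-5-hydroxy-3-methoxy-7-[(triisopropylsilyl)oxy]-4H-chromen-4-one
Product: 25 5-hydroxy-2-[5-hydroxy-4-methoxy-2-(methoxymethoxy)phenyl]-3-methoxy-7-[(triisopropylsilyl)oxy]-4H-chromen-4-one
Conditions: H2 (1 atm), 10% palladium on carbon (Pd/C), EtOAc, rt
Reagents that add atoms: none
Why: Hydrogenolysis of the aryl benzyl ether proceeds under neutral conditions that should leave the tetrasubstituted C2=C3 bond of the chromone, the silyl ether and the acetal intact.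

Step 13
Reactants: 25 5-hydroxy-2-[5-hydroxy-4-methoxy-2-(methoxymethoxy)phenyl]-3-methoxy-7-[(triisopropylsilyl)oxy]-4H-chromen-4-one
Product: 26 5-{5-hydroxy-3-methoxy-4-oxo-7-[(triisopropylsilyl)oxy]-4H-chromen-2-yl}-2-methoxy-4-(methoxymethoxy)phenyl acetate
Conditions: Ac2O (1.1 equiv), pyridine, CH2Cl2, 0 °C
Reagents that add atoms: acetic anhydride CC(=O)OC(C)=O
Why: With one equivalent of anhydride and no acyl-transfer catalyst, the free electron-rich 5'-phenol should be acylated far faster than the 5-hydroxyl, which is held in a hydrogen bond to the C4 carbonyl, while O7 and O2' are blocked.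

Step 14
Reactants: 26 5-{5-hydroxy-3-methoxy-4-oxo-7-[(triisopropylsilyl)oxy]-4H-chromen-2-yl}-2-methoxy-4-(methoxymethoxy)phenyl acetate
Product: 27 4-hydroxy-5-{5-hydroxy-3-methoxy-4-oxo-7-[(triisopropylsilyl)oxy]-4H-chromen-2-yl}-2-methoxyphenyl acetate
Conditions: ZnBr2, n-PrSH, CH2Cl2, 0 °C to rt
Reagents that add atoms: none
Why: Lewis-acid activation of the acetal with a thiol as trap cleaves the aryl methoxymethyl ether in an aprotic, non-basic medium, so the aryl acetate should survive and the methoxymethyl cation is intercepted before it can alkylate ring A.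

Step 15
Reactants: 27 4-hydroxy-5-{5-hydroxy-3-methoxy-4-oxo-7-[(triisopropylsilyl)oxy]-4H-chromen-2-yl}-2-methoxyphenyl acetate
Product: 28 5,7,2',5'-tetrahydroxy-3,4'-dimethoxyflavone 5'-acetate
Conditions: HF·pyridine, pyridine, THF, 0 °C to rt
Reagents that add atoms: none
Why: Fluoride cleaves the silyl ether of the acidic 7-phenol under mildly acidic buffered conditions, under which the aryl acetate should neither hydrolyse nor migrate.

Compound list
1 | 4-(benzyloxy)-3-methoxybenzaldehyde | COc1cc(C=O)ccc1OCc1ccccc1 | starting material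
2 | 4-(benzyloxy)-3-methoxyphenyl formate | O=COc1ccc(OCc2ccccc2)c(OC)c1 | intermediate
3 | 4-(benzyloxy)-3-methoxyphenol | COc1cc(O)ccc1OCc1ccccc1 | intermediate
4 | 1-(benzyloxy)-2-methoxy-4-(methoxymethoxy)benzene | COCOc1ccc(OCc2ccccc2)c(OC)c1 | intermediate
5 | 1-(benzyloxy)-5-bromo-2-methoxy-4-(methoxymethoxy)benzene | COCOc1cc(OC)c(OCc2ccccc2)cc1Br | intermediate
6 | [5-(benzyloxy)-4-methoxy-2-(methoxymethoxy)phenyl]lithium | [Li]c1cc(OCc2ccccc2)c(OC)cc1OCOC | intermediate
7 | 2-[5-(benzyloxy)-4-methoxy-2-(methoxymethoxy)phenyl]-4,4,5,5-tetramethyl-1,3,2-dioxaborolane | COCOc1cc(OC)c(OCc2ccccc2)cc1B1OC(C)(C)C(C)(C)O1 | intermediate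
8 | kojic acid, 5-hydroxy-2-(hydroxymethyl)-4H-pyran-4-one | OCc1cc(=O)c(O)co1 | starting material
9 | 2-bromo-3-hydroxy-6-(hydroxymethyl)-4H-pyran-4-one (6-bromokojic acid) | OCc1cc(=O)c(O)c(Br)o1 | intermediate
10 | 2-bromo-6-(hydroxymethyl)-3-methoxy-4H-pyran-4-one | COc1c(Br)oc(CO)cc1=O | intermediate
11 | 2-[5-(benzyloxy)-4-methoxy-2-(methoxymethoxy)phenyl]-6-(hydroxymethyl)-3-methoxy-4H-pyran-4-one | COCOc1cc(OC)c(OCc2ccccc2)cc1-c1oc(CO)cc(=O)c1OC | intermediate
12 | 6-[5-(benzyloxy)-4-methoxy-2-(methoxymethoxy)phenyl]-5-methoxy-4-oxo-4H-pyran-2-carbaldehyde | COCOc1cc(OC)c(OCc2ccccc2)cc1-c1oc(C=O)cc(=O)c1OC | intermediate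
13 | 6-[5-(benzyloxy)-4-methoxy-2-(methoxymethoxy)phenyl]-5-methoxy-4-oxo-4H-pyran-2-carboxylic acid | COCOc1cc(OC)c(OCc2ccccc2)cc1-c1oc(C(=O)O)cc(=O)c1OC | intermediate
14 | 6-[5-(benzyloxy)-4-methoxy-2-(methoxymethoxy)phenyl]-5-methoxy-4-oxo-4H-pyran-2-carbonyl chloride | COCOc1cc(OC)c(OCc2ccccc2)cc1-c1oc(C(Cl)=O)cc(=O)c1OC | intermediate
15 | 2-[5-(benzyloxy)-4-methoxy-2-(methoxymethoxy)phenyl]-6-(diazoacetyl)-3-methoxy-4H-pyran-4-one | [N-]=[N+]=CC(=O)c1cc(=O)c(OC)c(-c2cc(OCc3ccccc3)c(OC)cc2OCOC)o1 | intermediate
16 | acetylene | C#C | starting material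
17 | lithium acetylide (ethynyllithium) | [Li]C#C | intermediate
18 | lithium ethynolate | [Li]OC#C | intermediate
19 | (triisopropylsilyloxy)acetylene, (ethynyloxy)tri(propan-2-yl)silane | C#CO[Si](C(C)C)(C(C)C)C(C)C | intermediate
20 | 2-[5-(benzyloxy)-4-methoxy-2-(methoxymethoxy)phenyl]-3-methoxy-6-(2-oxoethenyl)-4H-pyran-4-one (pyranonyl ketene) | O=C=Cc1cc(=O)c(OC)c(-c2cc(OCc3ccccc3)c(OC)cc2OCOC)o1 | intermediate
21 | 2-[5-(benzyloxy)-4-methoxy-2-(methoxymethoxy)phenyl]-3-methoxy-6-{4-oxo-2-[(triisopropylsilyl)oxy]cyclobut-2-en-1-yl}-4H-pyran-4-one (racemic) | O=C1C=C(O[Si](C(C)C)(C(C)C)C(C)C)C1c1cc(=O)c(OC)c(-c2cc(OCc3ccccc3)c(OC)cc2OCOC)o1 | intermediate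
22 | 2-[5-(benzyloxy)-4-methoxy-2-(methoxymethoxy)phenyl]-3-methoxy-6-{(1E)-4-oxo-2-[(triisopropylsilyl)oxy]buta-1,3-dien-1-yl}-4H-pyran-4-one (dienylketene, ketenyl carbon cis to the pyranone) | O=C=C/C(O[Si](C(C)C)(C(C)C)C(C)C)=C\c1cc(=O)c(OC)c(-c2cc(OCc3ccccc3)c(OC)cc2OCOC)o1 | intermediate
23 | 2-[5-(benzyloxy)-4-methoxy-2-(methoxymethoxy)phenyl]-3-methoxy-7-[(triisopropylsilyl)oxy]-4H-chromene-4,5(4aH)-dione (racemic keto tautomer of 24) | COCOc1cc(OC)c(OCc2ccccc2)cc1C1=C(OC)C(=O)C2C(=O)C=C(O[Si](C(C)C)(C(C)C)C(C)C)C=C2O1 | intermediate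
24 | 2-[5-(benzyloxy)-4-methoxy-2-(methoxymethoxy)phenyl]-5-hydroxy-3-methoxy-7-[(triisopropylsilyl)oxy]-4H-chromen-4-one | COCOc1cc(OC)c(OCc2ccccc2)cc1-c1oc2cc(O[Si](C(C)C)(C(C)C)C(C)C)cc(O)c2c(=O)c1OC | intermediate
25 | 5-hydroxy-2-[5-hydroxy-4-methoxy-2-(methoxymethoxy)phenyl]-3-methoxy-7-[(triisopropylsilyl)oxy]-4H-chromen-4-one | COCOc1cc(OC)c(O)cc1-c1oc2cc(O[Si](C(C)C)(C(C)C)C(C)C)cc(O)c2c(=O)c1OC | intermediate
26 | 5-{5-hydroxy-3-methoxy-4-oxo-7-[(triisopropylsilyl)oxy]-4H-chromen-2-yl}-2-methoxy-4-(methoxymethoxy)phenyl acetate | COCOc1cc(OC)c(OC(C)=O)cc1-c1oc2cc(O[Si](C(C)C)(C(C)C)C(C)C)cc(O)c2c(=O)c1OC | intermediate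
27 | 4-hydroxy-5-{5-hydroxy-3-methoxy-4-oxo-7-[(triisopropylsilyl)oxy]-4H-chromen-2-yl}-2-methoxyphenyl acetate | COc1cc(O)c(-c2oc3cc(O[Si](C(C)C)(C(C)C)C(C)C)cc(O)c3c(=O)c2OC)cc1OC(C)=O | intermediate
28 | 5,7,2',5'-tetrahydroxy-3,4'-dimethoxyflavone 5'-acetate, 5-(5,7-dihydroxy-3-methoxy-4-oxo-4H-chromen-2-yl)-4-hydroxy-2-methoxyphenyl acetate | COc1cc(O)c(-c2oc3cc(O)cc(O)c3c(=O)c2OC)cc1OC(C)=O | target

Total step count: 15.
Longest linear sequence: 12 steps (steps 1–4, 7–9 and 11–15).

Steps most likely to fail

Step 11. The excited pyranone or the flavone that builds up may absorb the light and decompose, or the photogenerated carbene or ketene may be diverted before it meets the alkyne, so that little ketene enters the cycloaddition. The fallback makes the same ketene in the dark and sets out from diazoketone 15. Silver benzoate (PhCO2Ag) and Et3N in dioxane/H2O at rt effect the Arndt–Eistert homologation to {6-[5-(benzyloxy)-4-methoxy-2-(methoxymethoxy)phenyl]-5-methoxy-4-oxo-4H-pyran-2-yl}acetic acid F1. 1-Chloro-N,N,2-trimethylprop-1-en-1-amine in CH2Cl2 converts this acid into {6-[5-(benzyloxy)-4-methoxy-2-(methoxymethoxy)phenyl]-5-methoxy-4-oxo-4H-pyran-2-yl}acetyl chloride F2. Slow addition of this chloride to Et3N and siloxyalkyne 19 in toluene at 80 °C should dehydrochlorinate it to ketene 20, which then follows the thermal path through 21, 22 and 23. The fallback comes back to the route at 24.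

Step 10. Monolithium acetylide may disproportionate to insoluble dilithium acetylide before it is oxidised, or a second metalation may lead to silylation on carbon. The fallback makes the ynolate by base-induced fragmentation of an isoxazole instead of acetylide oxidation. It consumes no numbered compound: purchased 3-phenylisoxazole takes the place of acetylene 16 and lithium acetylide 17. Deprotonation at C5 with n-BuLi in THF at −78 °C gives 5-lithio-3-phenylisoxazole F3, which on warming to about −40 °C should cleave into benzonitrile and lithium ethynolate 18. The fallback rejoins the route at 18, which is silylated with TIPSOTf as in step 10 to give 19, separated from benzonitrile by distillation.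

Step 9. Diazomethane may add as a 1,3-dipole across the acyl-activated C5=C6 bond of the pyranone, or the acylation may end at the chloromethyl ketone. The fallback avoids diazomethane and sets out from acid 13 by way of its chloride 14. Negishi acylation with MeZnCl and Pd(PPh3)4 in THF at 0 °C should give 6-acetyl-2-[5-(benzyloxy)-4-methoxy-2-(methoxymethoxy)phenyl]-3-methoxy-4H-pyran-4-one F4. Its lithium enolate (LiHMDS, THF, −78 °C) is acylated with CF3CO2CH2CF3 to 4,4,4-trifluoro-1-{6-[5-(benzyloxy)-4-methoxy-2-(methoxymethoxy)phenyl]-5-methoxy-4-oxo-4H-pyran-2-yl}butane-1,3-dione F5, which is not isolated. Treatment with MsN3, Et3N and H2O in MeCN at rt (detrifluoroacetylative diazo transfer) then gives 15, where the fallback comes back to the route.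

Further compounds
F1 | step 11 | {6-[5-(benzyloxy)-4-methoxy-2-(methoxymethoxy)phenyl]-5-methoxy-4-oxo-4H-pyran-2-yl}acetic acid | OC(=O)Cc1cc(=O)c(OC)c(-c2cc(OCc3ccccc3)c(OC)cc2OCOC)o1
F2 | step 11 | {6-[5-(benzyloxy)-4-methoxy-2-(methoxymethoxy)phenyl]-5-methoxy-4-oxo-4H-pyran-2-yl}acetyl chloride | ClC(=O)Cc1cc(=O)c(OC)c(-c2cc(OCc3ccccc3)c(OC)cc2OCOC)o1
F3 | step 10 | 5-lithio-3-phenylisoxazole | [Li]c1cc(-c2ccccc2)no1
F4 | step 9 | 6-acetyl-2-[5-(benzyloxy)-4-methoxy-2-(methoxymethoxy)phenyl]-3-methoxy-4H-pyran-4-one | CC(=O)c1cc(=O)c(OC)c(-c2cc(OCc3ccccc3)c(OC)cc2OCOC)o1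
F5 | step 9 | 4,4,4-trifluoro-1-{6-[5-(benzyloxy)-4-methoxy-2-(methoxymethoxy)phenyl]-5-methoxy-4-oxo-4H-pyran-2-yl}butane-1,3-dione | O=C(CC(=O)C(F)(F)F)c1cc(=O)c(OC)c(-c2cc(OCc3ccccc3)c(OC)cc2OCOC)o1
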